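**Assumption:** the target has no stereocentre and no E/Z-isomerisable alkene (each side-chain alkene carries two identical methyl groups), so it is achiral and no stereocontrol is needed.

**Retrosynthetic overview**
1. Target 16 ⇐ bis-MOM ether 15; the last step only unmasks the two phenols.
2. 15 ⇐ trisubstituted quinone 11 + prenylstannane 12. This is the key C–C bond: BF3-promoted carbonyl allylation (1,2-addition) then [3,3] shift, a net Michael-type prenylation at the one free quinone carbon, followed by reoxidation.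
3. 11 ⇐ ortho-prenylphenol 10 (Fremy's salt) ⇐ 1,1-dimethylallyl aryl ether 9 (aromatic Claisen) ⇐ phenol 6 + chloroalkyne 7.
4. 6 ⇐ diaryl ether aldehyde 4 (Dakin) ⇐ SNAr of phenol 2 (from triol 1) on 2-fluoro-3-methoxybenzaldehyde 3.
5. Rings: no ring is built. Both six-membered rings are bought as benzenes; the quinone ring is made from the second benzene by oxidation (step 7), after the peracid step and before the key prenylation.

**Route**

Step 1
Reactants: 1 methyl 2,4,6-trihydroxybenzoate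
Product: 2 methyl 2-hydroxy-4,6-bis(methoxymethoxy)benzoate
Conditions: MOMCl (2.2 equiv), i-Pr2NEt (2.5 equiv), CH2Cl2, 0 °C → rt
Reagents that add atoms: chloromethyl methyl ether, COCCl
Why: Williamson-type O-alkylation (MOM protection) takes the 4-OH and one ortho-OH, while the last ortho-OH is held in a hydrogen bond to the ester carbonyl and stays free.

Step 2
Reactants: 2 methyl 2-hydroxy-4,6-bis(methoxymethoxy)benzoate; 3 2-fluoro-3-methoxybenzaldehyde
Product: 4 methyl 2-(2-formyl-6-methoxyphenoxy)-4,6-bis(methoxymethoxy)benzoate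
Conditions: K2CO3 (1.5 equiv), dry DMF, 100 °C
Reagents that add atoms: none
Why: Nucleophilic aromatic substitution (SNAr), in which the ortho-formyl group stabilises the Meisenheimer adduct so the only free phenoxide of 2 displaces fluoride; MOM ethers, ester and the non-enolisable aldehyde tolerate carbonate.

Step 3
Reactants: 4 methyl 2-(2-formyl-6-methoxyphenoxy)-4,6-bis(methoxymethoxy)benzoate
Product: 6 methyl 2-(2-hydroxy-6-methoxyphenoxy)-4,6-bis(methoxymethoxy)benzoate, via aryl formate 5 (not isolated)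
Conditions: mCPBA (1.5 equiv), CH2Cl2, 0 °C → rt; then K2CO3 (0.2 equiv), MeOH, 0 °C
Reagents that add atoms: mCPBA, OOC(=O)c1cccc(Cl)c1
Why: Baeyer–Villiger (Dakin-type) oxidation in which the oxygen-substituted aryl group migrates to give the formate, which catalytic methanolysis cleaves without touching the hindered methyl benzoate; it is run before any alkene is present.

Step 4
Reactants: 6 methyl 2-(2-hydroxy-6-methoxyphenoxy)-4,6-bis(methoxymethoxy)benzoate; 7 3-chloro-3-methylbut-1-yne
Product: 8 methyl 2-{2-methoxy-6-[(2-methylbut-3-yn-2-yl)oxy]phenoxy}-4,6-bis(methoxymethoxy)benzoate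
Conditions: DBU (1.5 equiv), CuCl2·2H2O (1 mol %), MeCN, 0 °C → rt
Reagents that add atoms: none
Why: Copper-catalysed O-alkylation of a phenol with a tertiary propargylic chloride (Godfrey conditions) gives the 1,1-dimethylpropargyl aryl ether under mild base.

Step 5
Reactants: 8 methyl 2-{2-methoxy-6-[(2-methylbut-3-yn-2-yl)oxy]phenoxy}-4,6-bis(methoxymethoxy)benzoate
Product: 9 methyl 2-{2-methoxy-6-[(2-methylbut-3-en-2-yl)oxy]phenoxy}-4,6-bis(methoxymethoxy)benzoate
Conditions: H2 (1 atm), Lindlar catalyst, quinoline, EtOAc, rt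
Reagents that add atoms: none
Why: Lindlar semi-hydrogenation stops at the terminal alkene and leaves arenes, ester and MOM acetals alone; no alkene geometry is at stake.

Step 6
Reactants: 9 methyl 2-{2-methoxy-6-[(2-methylbut-3-en-2-yl)oxy]phenoxy}-4,6-bis(methoxymethoxy)benzoate
Product: 10 methyl 2-[2-hydroxy-6-methoxy-3-(3-methylbut-2-en-1-yl)phenoxy]-4,6-bis(methoxymethoxy)benzoate
Conditions: N,N-diethylaniline, 130 °C, Ar
Reagents that add atoms: none
Why: Aromatic Claisen rearrangement ([3,3]-sigmatropic shift) to the only free ortho position, then tautomerisation; allyl inversion turns the 1,1-dimethylallyl ether into the linear prenyl group.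

Step 7
Reactants: 10 methyl 2-[2-hydroxy-6-methoxy-3-(3-methylbut-2-en-1-yl)phenoxy]-4,6-bis(methoxymethoxy)benzoate
Product: 11 methyl 2-{[2-methoxy-5-(3-methylbut-2-en-1-yl)-3,6-dioxocyclohexa-1,4-dien-1-yl]oxy}-4,6-bis(methoxymethoxy)benzoate
Conditions: Fremy's salt (2.5 equiv), KH2PO4 buffer, acetone/H2O, rt
Reagents that add atoms: potassium nitrosodisulfonate (Fremy's salt), [K+].[K+].[O]N(S(=O)(=O)[O-])S(=O)(=O)[O-]
Why: Teuber oxidation, in which the phenoxyl radical is trapped at the free para position to give the para-quinone; the protected, ester-deactivated benzoate ring and the prenyl alkene are inert to this one-electron oxidant.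

Step 8
Reactants: 11 methyl 2-{[2-methoxy-5-(3-methylbut-2-en-1-yl)-3,6-dioxocyclohexa-1,4-dien-1-yl]oxy}-4,6-bis(methoxymethoxy)benzoate; 12 tributyl(3-methylbut-2-en-1-yl)stannane
Product: 15 methyl 2-{[2-methoxy-4,5-bis(3-methylbut-2-en-1-yl)-3,6-dioxocyclohexa-1,4-dien-1-yl]oxy}-4,6-bis(methoxymethoxy)benzoate, via allyl quinol 13 (not isolated), via diprenylhydroquinone 14 (not isolated)
Conditions: BF3·OEt2 (2.5 equiv), CH2Cl2, −78 → −40 °C; sat. aq. NaHCO3 quench; then Ag2O, MgSO4, Et2O, rt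
Reagents that add atoms: none
Why: Naruta quinone prenylation, i.e. BF3-activated carbonyl allylation by the stannane through its γ-carbon (SE2′ 1,2-addition), then a [3,3] shift that places a linear prenyl group on the only unsubstituted ring carbon (net Michael-type conjugate prenylation, as in coenzyme Q syntheses), and Ag2O reoxidation of the hydroquinone; the transient quinol stereocentre is lost on aromatisation.

Step 9
Reactants: 15 methyl 2-{[2-methoxy-4,5-bis(3-methylbut-2-en-1-yl)-3,6-dioxocyclohexa-1,4-dien-1-yl]oxy}-4,6-bis(methoxymethoxy)benzoate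
Product: 16 atrovirinone
Conditions: 3 M aq. HCl/MeOH (1:5), rt → 40 °C
Reagents that add atoms: none
Why: Acid-catalysed acetal solvolysis (MOM deprotection) through oxocarbenium ions trapped by methanol; the mild temperature is chosen to spare the trisubstituted alkenes and the vinylogous ester groups of the quinone.

**Compound list**
1 | methyl 2,4,6-trihydroxybenzoate | COC(=O)c1c(O)cc(O)cc1O | starting material
2 | methyl 2-hydroxy-4,6-bis(methoxymethoxy)benzoate | COC(=O)c1c(O)cc(OCOC)cc1OCOC | intermediate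
3 | 2-fluoro-3-methoxybenzaldehyde | COc1cccc(C=O)c1F | starting material
4 | methyl 2-(2-formyl-6-methoxyphenoxy)-4,6-bis(methoxymethoxy)benzoate | COC(=O)c1c(OCOC)cc(OCOC)cc1Oc1c(C=O)cccc1OC | intermediate
5 | methyl 2-[2-(formyloxy)-6-methoxyphenoxy]-4,6-bis(methoxymethoxy)benzoate (aryl formate) | COC(=O)c1c(OCOC)cc(OCOC)cc1Oc1c(OC=O)cccc1OC | intermediate (not isolated)
6 | methyl 2-(2-hydroxy-6-methoxyphenoxy)-4,6-bis(methoxymethoxy)benzoate | COC(=O)c1c(OCOC)cc(OCOC)cc1Oc1c(O)cccc1OC | intermediate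
7 | 3-chloro-3-methylbut-1-yne | CC(C)(Cl)C#C | starting material
8 | methyl 2-{2-methoxy-6-[(2-methylbut-3-yn-2-yl)oxy]phenoxy}-4,6-bis(methoxymethoxy)benzoate | COC(=O)c1c(OCOC)cc(OCOC)cc1Oc1c(OC(C)(C)C#C)cccc1OC | intermediate
9 | methyl 2-{2-methoxy-6-[(2-methylbut-3-en-2-yl)oxy]phenoxy}-4,6-bis(methoxymethoxy)benzoate | COC(=O)c1c(OCOC)cc(OCOC)cc1Oc1c(OC(C)(C)C=C)cccc1OC | intermediate
10 | methyl 2-[2-hydroxy-6-methoxy-3-(3-methylbut-2-en-1-yl)phenoxy]-4,6-bis(methoxymethoxy)benzoate | COC(=O)c1c(OCOC)cc(OCOC)cc1Oc1c(O)c(CC=C(C)C)ccc1OC | intermediate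
11 | methyl 2-{[2-methoxy-5-(3-methylbut-2-en-1-yl)-3,6-dioxocyclohexa-1,4-dien-1-yl]oxy}-4,6-bis(methoxymethoxy)benzoate | COC(=O)c1c(OCOC)cc(OCOC)cc1OC1=C(OC)C(=O)C=C(CC=C(C)C)C1=O | intermediate
12 | tributyl(3-methylbut-2-en-1-yl)stannane | CCCC[Sn](CCCC)(CCCC)CC=C(C)C | starting material
13 | methyl 2-{[6-hydroxy-2-methoxy-5-(3-methylbut-2-en-1-yl)-6-(2-methylbut-3-en-2-yl)-3-oxocyclohexa-1,4-dien-1-yl]oxy}-4,6-bis(methoxymethoxy)benzoate (allyl quinol, racemic) | COC(=O)c1c(OCOC)cc(OCOC)cc1OC1=C(OC)C(=O)C=C(CC=C(C)C)C1(O)C(C)(C)C=C | intermediate (not isolated)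
14 | methyl 2-[2,5-dihydroxy-6-methoxy-3,4-bis(3-methylbut-2-en-1-yl)phenoxy]-4,6-bis(methoxymethoxy)benzoate (diprenylhydroquinone) | COC(=O)c1c(OCOC)cc(OCOC)cc1Oc1c(OC)c(O)c(CC=C(C)C)c(CC=C(C)C)c1O | intermediate (not isolated)
15 | methyl 2-{[2-methoxy-4,5-bis(3-methylbut-2-en-1-yl)-3,6-dioxocyclohexa-1,4-dien-1-yl]oxy}-4,6-bis(methoxymethoxy)benzoate | COC(=O)c1c(OCOC)cc(OCOC)cc1OC1=C(OC)C(=O)C(CC=C(C)C)=C(CC=C(C)C)C1=O | intermediate
16 | atrovirinone, methyl 2,4-dihydroxy-6-{[2-methoxy-4,5-bis(3-methylbut-2-en-1-yl)-3,6-dioxocyclohexa-1,4-dien-1-yl]oxy}benzoate | COC(=O)c1c(O)cc(O)cc1OC1=C(OC)C(=O)C(CC=C(C)C)=C(CC=C(C)C)C1=O | target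

**Summary**
Total step count: 9. Longest linear sequence: 9 steps (1 → 16); compounds 3, 7 and 12 are purchased.

The three steps most likely to fail, each with a fallback:

Step 2 (SNAr). The phenoxide of 2 is hindered and hydrogen-bonded, and the fluoride sits between two ortho substituents. The fallback sets out from 2 and comes back at 4. It replaces addition–elimination by a copper-catalysed Ullmann diaryl ether synthesis of 2 with commercial 2-bromo-3-methoxybenzaldehyde (COc1cccc(C=O)c1Br) using CuI, N,N-dimethylglycine and Cs2CO3 in dioxane at 90 °C, where the ortho-formyl group assists the copper step. This gives 4 directly and makes no new compound (F0).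

Step 8 (key prenylation). The quinone is crowded, and BF3 may attack the MOM ethers or cyclise the prenylhydroquinone. The fallback sets out from 11 and comes back at 14, which Ag2O then oxidises to 15 as before. It delivers the second prenyl group intramolecularly by the sequence already used in steps 4–6:
- Reduce 11 with aqueous Na2S2O4 in Et2O to methyl 2-[2,5-dihydroxy-6-methoxy-3-(3-methylbut-2-en-1-yl)phenoxy]-4,6-bis(methoxymethoxy)benzoate F1.
- Alkylate its less hindered hydroxyl (flanked by OMe and H) with 7 under DBU/CuCl2 to give methyl 2-{2-hydroxy-6-methoxy-5-[(2-methylbut-3-yn-2-yl)oxy]-3-(3-methylbut-2-en-1-yl)phenoxy}-4,6-bis(methoxymethoxy)benzoate F2.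
- Semi-hydrogenate over Lindlar catalyst to methyl 2-{2-hydroxy-6-methoxy-5-[(2-methylbut-3-en-2-yl)oxy]-3-(3-methylbut-2-en-1-yl)phenoxy}-4,6-bis(methoxymethoxy)benzoate F3.
- Heat in N,N-diethylaniline at 120 °C so that an aromatic Claisen rearrangement moves the allyl unit to the only free ring carbon, giving 14.

Step 9 (final deprotection). Protic acid may add to the prenyl alkenes or exchange the aryloxy group of the quinone for methoxy. The fallback sets out from 15 and comes back at 16. TMSOTf and 2,2′-bipyridyl in MeCN at 0 °C convert both aryl MOM ethers into aryl silyl ethers without free protic acid, giving methyl 2-{[2-methoxy-4,5-bis(3-methylbut-2-en-1-yl)-3,6-dioxocyclohexa-1,4-dien-1-yl]oxy}-4,6-bis[(trimethylsilyl)oxy]benzoate F4. Water at rt then hydrolyses the silyl ethers to 16.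

**Further compounds**
F0 | step 2 | none | none
F1 | step 8 | methyl 2-[2,5-dihydroxy-6-methoxy-3-(3-methylbut-2-en-1-yl)phenoxy]-4,6-bis(methoxymethoxy)benzoate | COC(=O)c1c(OCOC)cc(OCOC)cc1Oc1c(OC)c(O)cc(CC=C(C)C)c1O
F2 | step 8 | methyl 2-{2-hydroxy-6-methoxy-5-[(2-methylbut-3-yn-2-yl)oxy]-3-(3-methylbut-2-en-1-yl)phenoxy}-4,6-bis(methoxymethoxy)benzoate | COC(=O)c1c(OCOC)cc(OCOC)cc1Oc1c(OC)c(OC(C)(C)C#C)cc(CC=C(C)C)c1O
F3 | step 8 | methyl 2-{2-hydroxy-6-methoxy-5-[(2-methylbut-3-en-2-yl)oxy]-3-(3-methylbut-2-en-1-yl)phenoxy}-4,6-bis(methoxymethoxy)benzoate | COC(=O)c1c(OCOC)cc(OCOC)cc1Oc1c(OC)c(OC(C)(C)C=C)cc(CC=C(C)C)c1O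
F4 | step 9 | methyl 2-{[2-methoxy-4,5-bis(3-methylbut-2-en-1-yl)-3,6-dioxocyclohexa-1,4-dien-1-yl]oxy}-4,6-bis[(trimethylsilyl)oxy]benzoate | COC(=O)c1c(O[Si](C)(C)C)cc(O[Si](C)(C)C)cc1OC1=C(OC)C(=O)C(CC=C(C)C)=C(CC=C(C)C)C1=O
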